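**Retrosynthetic overview**
1. The bond cut first is the depside ester between the ring A carbonyl and O4 of ring B. The ring A O2 and O4 and the ring B carboxyl all travel as benzyl groups, so one hydrogenolysis ends the route.
2. The plan rests on the substitution pattern of ring B. The neighbouring carbons C1 (carboxyl) and C2 (heptyl) are the two alkyne carbons of a dec-2-ynoate, and C3 to C6, with oxygen on C4 and C6, are a 1,3-dioxygenated diene.
3. Ring B is the only ring that is built. A [4+2] cycloaddition of benzyl dec-2-ynoate to the bis(trimethylsilyl) dienol ether of dimedone makes C2-C3 and C1-C6, and extrusion of isobutylene aromatises the adduct.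
4. Ring A is bought as orsellinic acid and is only protected and activated. The order is ring B (steps 1 to 4), the ring A acyl chloride (steps 5 to 7), then union and deprotection (steps 8 and 9).

Key step: step 4

Remark: the target has no stereocentre, so no SMILES carries a descriptor (9 is racemic); ring B is numbered C1 = carboxyl carbon, C2 = heptyl carbon, C4 = depside oxygen carbon, C6 = chelated hydroxyl carbon; LDA is taken as the commercial solution.

Step 1
Reactants: 1 1-nonyne; 2 benzyl chloroformate
Product: 4 benzyl dec-2-ynoate, via non-1-ynyllithium 3 (not isolated)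
Conditions: n-BuLi (1.05 equiv), THF, -78 °C; then cannulated into 2 (1.3 equiv), THF, -78 °C to 0 °C
Reagents that add atoms: n-butyllithium, [Li]CCCC (its lithium stands only in 3)
Why: Deprotonation of the terminal alkyne and acyl substitution of the acetylide on the chloroformate (alkoxycarbonylation of a lithium acetylide) is standard, and inverse addition to excess 2 in the cold keeps the ynoate from being attacked a second time.

Step 2
Reactants: 5 dimedone
Product: 6 5,5-dimethyl-3-(trimethylsilyloxy)cyclohex-2-en-1-one
Conditions: TMSCl (1.2 equiv), Et3N (1.3 equiv), THF, 0 °C to rt; filtration under N2, distillation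
Reagents that add atoms: chlorotrimethylsilane, C[Si](C)(C)Cl
Why: O-silylation of the enol of a cyclic 1,3-diketone with an amine base (silyl enol ether formation) gives the vinylogous silyl ester, and the symmetry of 5 allows only one product.

Step 3
Reactants: 6 5,5-dimethyl-3-(trimethylsilyloxy)cyclohex-2-en-1-one
Product: 8 5,5-dimethyl-1,3-bis(trimethylsilyloxy)cyclohexa-1,3-diene, via lithium dienolate 7 (not isolated)
Conditions: LDA [LiN(iPr)2, commercial solution] (1.1 equiv), THF, -78 °C; TMSCl (1.3 equiv), -78 °C to rt; pentane, filtration, bulb-to-bulb distillation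
Reagents that add atoms: chlorotrimethylsilane, C[Si](C)(C)Cl; lithium diisopropylamide, [Li]N(C(C)C)C(C)C (its lithium stands only in 7)
Why: Kinetic alpha-prime deprotonation of the vinylogous silyl ester and O-silylation of the cross-conjugated dienolate (silyl dienol ether formation) should give 8, and because both oxygens end up with the same silyl group, deprotonation at the gamma methylene would lead to the same diene.

Step 4
Reactants: 4 benzyl dec-2-ynoate; 8 5,5-dimethyl-1,3-bis(trimethylsilyloxy)cyclohexa-1,3-diene
Product: 11 benzyl 2-heptyl-4,6-dihydroxybenzoate, via bicyclo[2.2.2]octadiene adduct 9 (not isolated), via bis(trimethylsilyloxy)arene 10 (not isolated)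
Conditions: 8 (3 equiv), neat, Ar, 150 °C, gas outlet open; then 1 M aq HCl, THF, rt
Reagents that add atoms: none
Why: Thermal normal-electron-demand [4+2] cycloaddition of the electron-rich diene 8 to the ynoate 4 gives the bicyclo[2.2.2]octa-2,5-diene 9, which at the same temperature loses its saturated CH2-CMe2 bridge as isobutylene in a retro-[4+2] step to give arene 10, and dilute acid then hydrolyses both aryl silyl ethers. This is the Alder-Rickert reaction, an established way to beta-resorcylates from dimedone-derived bis(silyloxy)dienes and beta-alkyl alk-2-ynoates. Ring B is closed intermolecularly by one concerted, asynchronous six-electron cycloaddition that forms C2-C3 and C1-C6, the diene carbons C4, C3, C2 and C1 becoming ring B C3, C4, C5 and C6 and the alkyne carbons becoming C1 and C2. No stereocentre remains, since the two bridgeheads of 9 form as a racemate and are flattened on aromatisation. The step needs regioselectivity, and the diene secures it, because both silyloxy groups push electron density onto the unsubstituted diene terminus, which bonds to the electrophilic heptyl-bearing beta-carbon of 4 and so places the oxygens ortho and para to the ester. Cycloreversion takes the isobutylene bridge because only that path gives an arene, and the [1,5]-hydrogen shift open to 8 at this temperature is degenerate, so the excess diene does not scramble.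

Step 5
Reactants: 12 orsellinic acid
Product: 13 benzyl 2,4-bis(benzyloxy)-6-methylbenzoate
Conditions: BnBr (3.5 equiv), K2CO3 (4 equiv), DMF, rt then 60 °C
Reagents that add atoms: benzyl bromide, BrCc1ccccc1
Why: Carboxylate alkylation and Williamson etherification (SN2 on benzyl bromide) benzylate all three acidic sites, the carboxylate reacting first at rt so that decarboxylation is blocked before the mixture is warmed to etherify the chelated 2-hydroxyl.

Step 6
Reactants: 13 benzyl 2,4-bis(benzyloxy)-6-methylbenzoate
Product: 15 2,4-bis(benzyloxy)-6-methylbenzoic acid, via potassium carboxylate 14 (not isolated)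
Conditions: KOH (excess), DMSO/H2O, 90 °C; then 2 M aq HCl, 0 °C, pH 2
Reagents that add atoms: potassium hydroxide, [K+].[OH-]
Why: Saponification of the doubly ortho-substituted ester needs poorly solvated hydroxide in hot aqueous DMSO, conditions to which the aryl benzyl ethers are inert, and cold acidification frees the acid without decarboxylation.

Step 7
Reactants: 15 2,4-bis(benzyloxy)-6-methylbenzoic acid
Product: 16 2,4-bis(benzyloxy)-6-methylbenzoyl chloride
Conditions: (COCl)2 (1.3 equiv), DMF (cat.), CH2Cl2, 0 °C to rt; evaporated and used crude
Reagents that add atoms: oxalyl chloride, O=C(Cl)C(=O)Cl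
Why: Acid chloride formation through the catalytic chloroiminium (Vilsmeier-type) species runs at or below rt with only gaseous by-products, which spares the benzyl ethers.

Step 8
Reactants: 11 benzyl 2-heptyl-4,6-dihydroxybenzoate; 16 2,4-bis(benzyloxy)-6-methylbenzoyl chloride
Product: 17 benzyl 4-{[2,4-bis(benzyloxy)-6-methylbenzoyl]oxy}-2-heptyl-6-hydroxybenzoate
Conditions: Et3N (1.5 equiv), DMAP (0.1 equiv), CH2Cl2, 0 °C to rt; 16 (1.05 equiv) added slowly
Reagents that add atoms: none
Why: In this DMAP-catalysed acylation of a phenol by an acyl chloride, the 4-hydroxyl is free and the more acidic one, whereas the 6-hydroxyl is held in a six-membered hydrogen bond to the ester carbonyl, so about one equivalent of 16 should esterify O4 only.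

Step 9
Reactants: 17 benzyl 4-{[2,4-bis(benzyloxy)-6-methylbenzoyl]oxy}-2-heptyl-6-hydroxybenzoate
Product: 18 4-[(2,4-dihydroxy-6-methylbenzoyl)oxy]-2-heptyl-6-hydroxybenzoic acid (target)
Conditions: H2 (1 atm), 10% Pd/C, EtOAc, rt
Reagents that add atoms: none
Why: Catalytic hydrogenolysis cleaves the benzyl ester and both benzyl ethers at their benzylic C-O bonds and leaves the aryl ester link untouched, and the non-nucleophilic solvent excludes alcoholysis of the depside.

**Compound list**
1 | 1-nonyne | CCCCCCCC#C | starting material
2 | benzyl chloroformate | O=C(Cl)OCc1ccccc1 | starting material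
3 | non-1-ynyllithium | [Li]C#CCCCCCCC | intermediate
4 | benzyl dec-2-ynoate | CCCCCCCC#CC(=O)OCc1ccccc1 | intermediate
5 | dimedone (5,5-dimethylcyclohexane-1,3-dione) | CC1(C)CC(=O)CC(=O)C1 | starting material
6 | 5,5-dimethyl-3-(trimethylsilyloxy)cyclohex-2-en-1-one | CC1(C)CC(=O)C=C(O[Si](C)(C)C)C1 | intermediate
7 | lithium 5,5-dimethyl-3-(trimethylsilyloxy)cyclohexa-1(6),2-dien-1-olate (cross-conjugated dienolate) | [Li]OC1=CC(C)(C)CC(O[Si](C)(C)C)=C1 | intermediate
8 | 5,5-dimethyl-1,3-bis(trimethylsilyloxy)cyclohexa-1,3-diene | CC1(C)CC(O[Si](C)(C)C)=CC(O[Si](C)(C)C)=C1 | intermediate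
9 | benzyl 3-heptyl-8,8-dimethyl-1,5-bis(trimethylsilyloxy)bicyclo[2.2.2]octa-2,5-diene-2-carboxylate (racemic) | C[Si](C)(C)OC12CC(C)(C)C(C(O[Si](C)(C)C)=C1)C(CCCCCCC)=C2C(=O)OCc1ccccc1 | intermediate
10 | benzyl 2-heptyl-4,6-bis(trimethylsilyloxy)benzoate | CCCCCCCc1cc(O[Si](C)(C)C)cc(O[Si](C)(C)C)c1C(=O)OCc1ccccc1 | intermediate
11 | benzyl 2-heptyl-4,6-dihydroxybenzoate (= benzyl 6-heptyl-2,4-dihydroxybenzoate) | CCCCCCCc1cc(O)cc(O)c1C(=O)OCc1ccccc1 | intermediate
12 | orsellinic acid (2,4-dihydroxy-6-methylbenzoic acid) | Cc1cc(O)cc(O)c1C(=O)O | starting material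
13 | benzyl 2,4-bis(benzyloxy)-6-methylbenzoate | Cc1cc(OCc2ccccc2)cc(OCc2ccccc2)c1C(=O)OCc1ccccc1 | intermediate
14 | potassium 2,4-bis(benzyloxy)-6-methylbenzoate | Cc1cc(OCc2ccccc2)cc(OCc2ccccc2)c1C(=O)[O-].[K+] | intermediate
15 | 2,4-bis(benzyloxy)-6-methylbenzoic acid | Cc1cc(OCc2ccccc2)cc(OCc2ccccc2)c1C(=O)O | intermediate
16 | 2,4-bis(benzyloxy)-6-methylbenzoyl chloride | Cc1cc(OCc2ccccc2)cc(OCc2ccccc2)c1C(=O)Cl | intermediate
17 | benzyl 4-{[2,4-bis(benzyloxy)-6-methylbenzoyl]oxy}-2-heptyl-6-hydroxybenzoate | CCCCCCCc1cc(OC(=O)c2c(C)cc(OCc3ccccc3)cc2OCc2ccccc2)cc(O)c1C(=O)OCc1ccccc1 | intermediate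
18 | 4-[(2,4-dihydroxy-6-methylbenzoyl)oxy]-2-heptyl-6-hydroxybenzoic acid (CNP0227363.0) | CCCCCCCc1cc(OC(=O)c2c(C)cc(O)cc2O)cc(O)c1C(=O)O | target

**Step count**
Total: 9 steps. The longest linear sequence is 5 steps: steps 2, 3, 4, 8 and 9 from dimedone, equal in length to steps 5, 6, 7, 8 and 9 from orsellinic acid.

**Steps most likely to fail**

Step 4.
- What may go wrong: the cycloaddition may be too slow. The beta-carbon of 4 carries an alkyl chain, and the diene terminus that must bond to it sits next to the quaternary carbon. During long heating the diene would then be lost by protodesilylation and the ynoate by oligomerisation.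
- Fallback: this gives up ring construction and sets out from 13, coming back at 11. Compound 13 is deprotonated at its aryl methyl group with LDA in THF at -78 °C (lateral lithiation of an ortho-toluate). The benzylic anion is alkylated with 1-iodohexane to give benzyl 2,4-bis(benzyloxy)-6-heptylbenzoate F1. Hydrogenolysis (H2, Pd/C, EtOAc) removes all three benzyl groups to give 2-heptyl-4,6-dihydroxybenzoic acid F2. The carboxylate alone is then alkylated with BnBr (1 equiv) and KHCO3 in DMF at rt, which returns 11.

Step 8.
- What may go wrong: addition to the doubly ortho-substituted acyl chloride may be slow. Acylation of the chelated 6-hydroxyl under base and hydrolysis of the acyl chloride could then compete with esterification at O4.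
- Fallback: this leaves the acyl chloride and base behind. It sets out from 15 and 11 and comes back at 17, so step 7 drops out. The acid and the phenol are stirred with (CF3CO)2O in toluene at rt, which converts 15 into 2,4-bis(benzyloxy)-6-methylbenzoic trifluoroacetic anhydride F3. This electron-rich 2,6-disubstituted aroyl derivative reacts by a dissociative, acylium-like path that ortho substituents do not slow. With no base present the 6-hydroxyl is never deprotonated and stays chelated. Any aryl trifluoroacetate that forms is hydrolysed on aqueous work-up.

Step 3.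
- What may go wrong: the amide base may attack silicon in 6, the dienolate may silylate partly on carbon, and the labile diene may hydrolyse during isolation.
- Fallback: this replaces the lithium enolate by soft enolisation. It sets out from 5 and comes back at 8 in one flask, using TMSOTf (2.2 equiv) and Et3N (3 equiv) in Et2O at 0 °C to rt. Compound 5 is silylated to 6, and a second silylation on the carbonyl oxygen gives the symmetrical 5,5-dimethyl-1,3-bis(trimethylsilyloxy)cyclohexenylium triflate F4. The amine removes a proton from either flanking methylene of F4, and both choices give 8. The ammonium triflate separates as a lower phase, and the ether layer is concentrated and distilled without aqueous contact.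

**Further compounds**
F1 | step 4 | benzyl 2,4-bis(benzyloxy)-6-heptylbenzoate | CCCCCCCc1cc(OCc2ccccc2)cc(OCc2ccccc2)c1C(=O)OCc1ccccc1
F2 | step 4 | 2-heptyl-4,6-dihydroxybenzoic acid | CCCCCCCc1cc(O)cc(O)c1C(=O)O
F3 | step 8 | 2,4-bis(benzyloxy)-6-methylbenzoic trifluoroacetic anhydride | Cc1cc(OCc2ccccc2)cc(OCc2ccccc2)c1C(=O)OC(=O)C(F)(F)F
F4 | step 3 | 5,5-dimethyl-1,3-bis(trimethylsilyloxy)cyclohexenylium triflate | CC1(C)CC(O[Si](C)(C)C)=CC(=[O+][Si](C)(C)C)C1.[O-]S(=O)(=O)C(F)(F)F
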